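The plan cuts the O1–C2 bond of pyran ring C, a benzylic aryl ether that ties the ring A oxygen to the carbon bearing ring B. Opened there, the trans-2,4-diarylchroman becomes an acyclic 1,3-diarylpropanol. Its two stereocentres are installed independently by catalysts: C4 by enantioselective aryl transfer to a chalcone, and C2 as an (S)-carbinol by transfer hydrogenation. A single Mitsunobu operation then forms O1–C2, closes ring C and inverts C2 to (R). Its substrate is the (1S,3S) phenol-alcohol, benzylated at the five other oxygens and already carrying the 9-phenylnonanoyl chain on phloroglucinol ring D.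

Key step: step 8

Ring labels: A is the benzo ring of the chroman, B the 2-aryl group, C the pyran and D the acylphloroglucinol ring. Chroman numbering (O1, C2, C3, C4, C4a, C8a) is also used for the open-chain compounds.

Assumption: 1,3,5-tris(benzyloxy)benzene, the tribenzyl ether of phloroglucinol, is bought as such.

Assumption: in step 6 the (R,R)-diene is assigned to Re-face delivery at Cβ by analogy with other acyclic E-enones. The (S,S)-ligand is equally available and would be used if a pilot run showed the opposite sense.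

Step 1
Reactants: 1 1,3,5-tris(benzyloxy)benzene; 2 9-phenylnonanoic acid
Product: 4 1-[2,4,6-tris(benzyloxy)phenyl]-9-phenylnonan-1-one, via mixed anhydride 3 (not isolated)
Conditions: 2 (1.2 equiv), (CF3CO)2O (1.1 equiv), CH2Cl2, 0 °C; then 1, 0 °C → rt
Reagents that add atoms: none
Why: Friedel–Crafts acylation by the acyl trifluoroacetate needs no Lewis acid on a ring activated by three alkoxy groups, so the benzyl ethers should survive, the unactivated terminal phenyl ring stays out of the reaction and the ketone formed damps the ring enough to stop at monoacylation.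

Step 2
Reactants: 4 1-[2,4,6-tris(benzyloxy)phenyl]-9-phenylnonan-1-one
Product: 6 2,4,6-tris(benzyloxy)-3-(9-phenylnonanoyl)benzaldehyde, via aryl iminium chloride 5 (not isolated)
Conditions: POCl3 (1.5 equiv), DMF, 0 → 50 °C; then aq NaOAc, rt
Reagents that add atoms: N,N-dimethylformamide CN(C)C=O; water O
Why: Vilsmeier–Haack formylation should still be fast because the two free ring positions of 4 are equivalent, each lies ortho/para to all three benzyloxy groups and the ketone is twisted out of conjugation, while the coplanar formyl group then blocks a second attack.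

Step 3
Reactants: 6 2,4,6-tris(benzyloxy)-3-(9-phenylnonanoyl)benzaldehyde; 7 1-[4-(benzyloxy)phenyl]ethan-1-one
Product: 9 (E)-1-[4-(benzyloxy)phenyl]-3-[2,4,6-tris(benzyloxy)-3-(9-phenylnonanoyl)phenyl]prop-2-en-1-one, via aldol adduct 8 (not isolated)
Conditions: KOH, EtOH/THF, rt → 40 °C
Reagents that add atoms: none
Why: Claisen–Schmidt condensation, in which the aldehyde cannot enolise, the unhindered methyl ketone 7 condenses far faster than the shielded nonanoyl ketone, and E1cB loss of water from 8 should give the conjugated E-alkene as the thermodynamic product.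

Step 4
Reactants: 10 4-bromobenzene-1,3-diol
Product: 11 5-(benzyloxy)-2-bromophenol
Conditions: BnBr (1.0 equiv), K2CO3 (1.0 equiv), acetone, rt → 40 °C
Reagents that add atoms: benzyl bromide BrCc1ccccc1
Why: Williamson etherification with one equivalent of halide should favour, on steric grounds, the hydroxyl para to bromine, and the regioisomer and the dibenzyl ether are removed by chromatography at this cheap early stage.

Step 5
Reactants: 11 5-(benzyloxy)-2-bromophenol
Product: 14 [4-(benzyloxy)-2-hydroxyphenyl]boronic acid, via dilithio species 12 (not isolated), via lithium arylborate 13 (not isolated)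
Conditions: n-BuLi (2.2 equiv), THF, −78 °C; B(OiPr)3, −78 °C → rt; dil. aq HCl to pH 5
Reagents that add atoms: triisopropyl borate CC(C)OB(OC(C)C)OC(C)C; water O
Why: Phenol deprotonation, bromine–lithium exchange and borate trapping is the standard way to 2-hydroxyarylboronic acids, the exchange at −78 °C being faster than metalation of the benzylic CH2 and the weakly acidic work-up limiting protodeboronation.

Step 6
Reactants: 9 (E)-1-[4-(benzyloxy)phenyl]-3-[2,4,6-tris(benzyloxy)-3-(9-phenylnonanoyl)phenyl]prop-2-en-1-one; 14 [4-(benzyloxy)-2-hydroxyphenyl]boronic acid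
Product: 15 1-[2,4,6-tris(benzyloxy)-3-{(1S)-1-[4-(benzyloxy)-2-hydroxyphenyl]-3-[4-(benzyloxy)phenyl]-3-oxopropyl}phenyl]-9-phenylnonan-1-one
Conditions: [RhCl(C2H4)2]2 (2.5 mol %), (R,R)-Ph-bod* = (1R,4R)-2,5-diphenylbicyclo[2.2.2]octa-2,5-diene (5.5 mol %), KOH (0.5 equiv), 14 (2.5 equiv, in portions), dioxane/H2O 10:1, 40 °C
Reagents that add atoms: none
Why: Hayashi–Miyaura asymmetric 1,4-addition, in which the aryl–rhodium species formed by transmetalation binds the E-enone within the C2-symmetric diene pocket, inserts at the Re face of Cβ and is released by hydrolysis of the oxa-π-allyl rhodium, setting C4 as (S) under ligand control, while the free ortho hydroxyl keeps the nucleophile as slim as possible for this crowded β-carbon and the isolated nonanoyl ketone offers no acceptor site.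

Step 7
Reactants: 15 1-[2,4,6-tris(benzyloxy)-3-{(1S)-1-[4-(benzyloxy)-2-hydroxyphenyl]-3-[4-(benzyloxy)phenyl]-3-oxopropyl}phenyl]-9-phenylnonan-1-one
Product: 16 1-[2,4,6-tris(benzyloxy)-3-{(1S,3S)-1-[4-(benzyloxy)-2-hydroxyphenyl]-3-[4-(benzyloxy)phenyl]-3-hydroxypropyl}phenyl]-9-phenylnonan-1-one
Conditions: RuCl(p-cymene)[(S,S)-TsDPEN] (2 mol %), HCO2H/Et3N 1:1, EtOAc, 35 °C
Reagents that add atoms: none
Why: Noyori–Ikariya asymmetric transfer hydrogenation, in which the (S,S)-catalyst passes hydride and proton to the Re face of the 4-benzyloxyphenyl ketone through its CH/π-organised six-membered transition state and so sets the C2 carbinol as (S) irrespective of C4, tolerates the free phenol that would consume a borane reagent and steer it internally, and should leave the nonanoyl ketone alone because two ortho benzyloxy groups twist and shield it.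

Step 8
Reactants: 16 1-[2,4,6-tris(benzyloxy)-3-{(1S,3S)-1-[4-(benzyloxy)-2-hydroxyphenyl]-3-[4-(benzyloxy)phenyl]-3-hydroxypropyl}phenyl]-9-phenylnonan-1-one
Product: 18 1-[2,4,6-tris(benzyloxy)-3-{(2R,4S)-7-(benzyloxy)-2-[4-(benzyloxy)phenyl]-3,4-dihydro-2H-chromen-4-yl}phenyl]-9-phenylnonan-1-one, via alkoxyphosphonium phenoxide 17 (not isolated)
Conditions: PPh3 (1.5 equiv), DIAD (1.5 equiv, slow addition), toluene (0.01 M), −20 → 0 °C
Reagents that add atoms: none
Why: PPh3 and DIAD form the betaine, the ring A phenol protonates it and phosphorus passes to the C2 hydroxyl, so that the alkoxyphosphonium phenoxide 17 carries nucleophile and leaving group in one molecule, and the phenoxide oxygen then attacks C2 from the side opposite to the departing Ph3P=O. The closest known reaction type is the Mitsunobu cyclisation of 1-aryl-3-(2-hydroxyaryl)propan-1-ols to 2-arylchromans, which proceeds with inversion. Ring C closes in the 6-exo-tet mode, the breaking C2–O bond lying outside the new ring. The C2 stereocentre is controlled by the stereospecific SN2 course alone, the (S)-carbinol becoming (2R) while C4 (S) is a spectator, so the 2,4-trans relation follows from the catalyst chosen in step 7. The selectivity needed is displacement ahead of ionisation to the 4-benzyloxybenzyl cation and ahead of elimination; a tethered phenoxide generated next to the leaving group, a non-ionising solvent, high dilution and sub-zero temperature, together with the absence of any second acidic OH, should secure it. Any leakage would lower only the diastereomeric purity, which chromatography can restore, since C4 fixes the absolute series.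

Step 9
Reactants: 18 1-[2,4,6-tris(benzyloxy)-3-{(2R,4S)-7-(benzyloxy)-2-[4-(benzyloxy)phenyl]-3,4-dihydro-2H-chromen-4-yl}phenyl]-9-phenylnonan-1-one
Product: 19 1-[2,4,6-trihydroxy-3-{(2R,4S)-7-hydroxy-2-(4-hydroxyphenyl)-3,4-dihydro-2H-chromen-4-yl}phenyl]-9-phenylnonan-1-one
Conditions: H2 (1 atm), 10% Pd/C, EtOAc/EtOH, rt
Reagents that add atoms: none
Why: Catalytic hydrogenolysis under neutral conditions cleaves the five primary benzyl aryl ethers much faster than the secondary, ring-bound O1–C2 bond, the hindered ketone turns into an unreactive chelated vinylogous acid as it is unmasked, and neither stereocentre is touched.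

Compound list
1 | 1,3,5-tris(benzyloxy)benzene | c1c(OCc2ccccc2)cc(OCc2ccccc2)cc1OCc1ccccc1 | starting material
2 | 9-phenylnonanoic acid | OC(=O)CCCCCCCCc1ccccc1 | starting material
3 | 9-phenylnonanoic trifluoroacetic anhydride | O=C(CCCCCCCCc1ccccc1)OC(=O)C(F)(F)F | intermediate
4 | 1-[2,4,6-tris(benzyloxy)phenyl]-9-phenylnonan-1-one | O=C(CCCCCCCCc1ccccc1)c1c(OCc2ccccc2)cc(OCc2ccccc2)cc1OCc1ccccc1 | intermediate
5 | N-{[2,4,6-tris(benzyloxy)-3-(9-phenylnonanoyl)phenyl]methylidene}-N-methylmethanaminium chloride | O=C(CCCCCCCCc1ccccc1)c1c(OCc2ccccc2)cc(OCc2ccccc2)c(C=[N+](C)C)c1OCc1ccccc1.[Cl-] | intermediate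
6 | 2,4,6-tris(benzyloxy)-3-(9-phenylnonanoyl)benzaldehyde | O=C(CCCCCCCCc1ccccc1)c1c(OCc2ccccc2)cc(OCc2ccccc2)c(C=O)c1OCc1ccccc1 | intermediate
7 | 1-[4-(benzyloxy)phenyl]ethan-1-one | CC(=O)c1ccc(OCc2ccccc2)cc1 | starting material
8 | 1-[2,4,6-tris(benzyloxy)-3-{3-[4-(benzyloxy)phenyl]-1-hydroxy-3-oxopropyl}phenyl]-9-phenylnonan-1-one (racemic aldol adduct) | O=C(CCCCCCCCc1ccccc1)c1c(OCc2ccccc2)cc(OCc2ccccc2)c(C(O)CC(=O)c2ccc(OCc3ccccc3)cc2)c1OCc1ccccc1 | intermediate
9 | (E)-1-[4-(benzyloxy)phenyl]-3-[2,4,6-tris(benzyloxy)-3-(9-phenylnonanoyl)phenyl]prop-2-en-1-one | O=C(CCCCCCCCc1ccccc1)c1c(OCc2ccccc2)cc(OCc2ccccc2)c(/C=C/C(=O)c2ccc(OCc3ccccc3)cc2)c1OCc1ccccc1 | intermediate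
10 | 4-bromobenzene-1,3-diol | Oc1ccc(Br)c(O)c1 | starting material
11 | 5-(benzyloxy)-2-bromophenol | Oc1cc(OCc2ccccc2)ccc1Br | intermediate
12 | lithium 5-(benzyloxy)-2-lithiophenolate | [Li]Oc1cc(OCc2ccccc2)ccc1[Li] | intermediate
13 | dilithium [4-(benzyloxy)-2-oxidophenyl]tri(propan-2-yloxy)borate | CC(C)O[B-](OC(C)C)(OC(C)C)c1ccc(OCc2ccccc2)cc1[O-].[Li+].[Li+] | intermediate
14 | [4-(benzyloxy)-2-hydroxyphenyl]boronic acid | OB(O)c1ccc(OCc2ccccc2)cc1O | intermediate
15 | 1-[2,4,6-tris(benzyloxy)-3-{(1S)-1-[4-(benzyloxy)-2-hydroxyphenyl]-3-[4-(benzyloxy)phenyl]-3-oxopropyl}phenyl]-9-phenylnonan-1-one | O=C(CCCCCCCCc1ccccc1)c1c(OCc2ccccc2)cc(OCc2ccccc2)c([C@@H](CC(=O)c2ccc(OCc3ccccc3)cc2)c2ccc(OCc3ccccc3)cc2O)c1OCc1ccccc1 | intermediate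
16 | 1-[2,4,6-tris(benzyloxy)-3-{(1S,3S)-1-[4-(benzyloxy)-2-hydroxyphenyl]-3-[4-(benzyloxy)phenyl]-3-hydroxypropyl}phenyl]-9-phenylnonan-1-one | O=C(CCCCCCCCc1ccccc1)c1c(OCc2ccccc2)cc(OCc2ccccc2)c([C@@H](C[C@H](O)c2ccc(OCc3ccccc3)cc2)c2ccc(OCc3ccccc3)cc2O)c1OCc1ccccc1 | intermediate
17 | zwitterion of 16 with the C2 oxygen bound to triphenylphosphonium and the ring A phenol as phenoxide, (1S,3S) | O=C(CCCCCCCCc1ccccc1)c1c(OCc2ccccc2)cc(OCc2ccccc2)c([C@@H](C[C@H](O[P+](c2ccccc2)(c2ccccc2)c2ccccc2)c2ccc(OCc3ccccc3)cc2)c2ccc(OCc3ccccc3)cc2[O-])c1OCc1ccccc1 | intermediate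
18 | 1-[2,4,6-tris(benzyloxy)-3-{(2R,4S)-7-(benzyloxy)-2-[4-(benzyloxy)phenyl]-3,4-dihydro-2H-chromen-4-yl}phenyl]-9-phenylnonan-1-one | O=C(CCCCCCCCc1ccccc1)c1c(OCc2ccccc2)cc(OCc2ccccc2)c([C@H]2C[C@H](c3ccc(OCc4ccccc4)cc3)Oc3cc(OCc4ccccc4)ccc32)c1OCc1ccccc1 | intermediate
19 | 1-[2,4,6-trihydroxy-3-{(2R,4S)-7-hydroxy-2-(4-hydroxyphenyl)-3,4-dihydro-2H-chromen-4-yl}phenyl]-9-phenylnonan-1-one | O=C(CCCCCCCCc1ccccc1)c1c(O)cc(O)c([C@H]2C[C@H](c3ccc(O)cc3)Oc3cc(O)ccc32)c1O | target

Total step count: 9. Longest linear sequence: 7 (steps 1, 2, 3, 6, 7, 8, 9).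

Steps most likely to fail

1. Step 8.
- **Risk:** the activated C2–O bond may ionise before it is displaced, which would leak stereochemistry at C2. Elimination towards the styrene is the other side path.
- **Idea of the fallback:** nothing is substituted at C2. The carbinol oxygen itself becomes O1, and the O1–C8a bond is made with retention.
- **Course:** the fallback sets out from 15.
  - Triflation of the ring A phenol (PhNTf2, K2CO3, DMF, rt) should give the aryl triflate ketone F1.
  - Transfer hydrogenation with the antipodal catalyst RuCl(p-cymene)[(R,R)-TsDPEN] under the step 7 conditions should give the (1S,3R)-carbinol triflate F2.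
  - Intramolecular palladium-catalysed aryl etherification (Pd(OAc)2, 2-(di-tert-butylphosphino)-1,1'-binaphthyl, Cs2CO3, toluene, 70 °C) leaves the carbinol C–O bond untouched and comes back to the route at 18.

2. Step 6.
- **Risk:** migratory insertion at a β-carbon flanked by two ortho benzyloxy groups may be slow, so that protodeboronation uses up the boronic acid. Facial discrimination may also be too weak.
- **Idea of the fallback:** the C4–aryl bond is made with a stoichiometric organocopper reagent without enantiocontrol, and the sorting of the antipodes is moved to the reduction.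
- **Course:** the fallback sets out from 9 and from 12, generated from 11 as in step 5.
  - CuBr·SMe2 (0.5 equiv per 12, THF, −78 °C) should convert 12 into the lithium diarylcuprate F3.
  - 1,4-Addition of F3 to 9 (−78 → −20 °C, then aq NH4Cl) should give the racemic ketone F4.
  - The step 7 conditions then reduce both antipodes under catalyst control to (3S)-carbinols. The unwanted (1R,3S)-diol F5 is removed by chromatography, and the route is rejoined at 16.

3. Step 7.
- **Risk:** hydride transfer to an electron-rich, β-branched ketone that partly rests as its cyclic hemiketal may be sluggish. That tautomer may dehydrate, and the free phenol may lower facial selectivity.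
- **Idea of the fallback:** protection, oxazaborolidine-controlled reduction, then deprotection without acid.
- **Course:** the fallback sets out from 15.
  - t-BuMe2SiCl and imidazole in DMF should give the silyl ether ketone F6.
  - Corey–Bakshi–Shibata reduction ((R)-2-methyl-CBS-oxazaborolidine, BH3·SMe2, toluene, −20 °C) should give the silyl ether (3S)-carbinol F7.
  - Bu4NF buffered with AcOH (THF, 0 °C) frees the phenol and comes back to the route at 16.

Further compounds
F1 | step 8 | aryl triflate ketone, 1-[2,4,6-tris(benzyloxy)-3-{(1S)-1-[4-(benzyloxy)-2-(trifluoromethanesulfonyloxy)phenyl]-3-[4-(benzyloxy)phenyl]-3-oxopropyl}phenyl]-9-phenylnonan-1-one | O=C(CCCCCCCCc1ccccc1)c1c(OCc2ccccc2)cc(OCc2ccccc2)c([C@@H](CC(=O)c2ccc(OCc3ccccc3)cc2)c2ccc(OCc3ccccc3)cc2OS(=O)(=O)C(F)(F)F)c1OCc1ccccc1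
F2 | step 8 | (1S,3R)-carbinol triflate, 1-[2,4,6-tris(benzyloxy)-3-{(1S,3R)-1-[4-(benzyloxy)-2-(trifluoromethanesulfonyloxy)phenyl]-3-[4-(benzyloxy)phenyl]-3-hydroxypropyl}phenyl]-9-phenylnonan-1-one | O=C(CCCCCCCCc1ccccc1)c1c(OCc2ccccc2)cc(OCc2ccccc2)c([C@@H](C[C@@H](O)c2ccc(OCc3ccccc3)cc2)c2ccc(OCc3ccccc3)cc2OS(=O)(=O)C(F)(F)F)c1OCc1ccccc1
F3 | step 6 | lithium diarylcuprate, trilithium bis[4-(benzyloxy)-2-oxidophenyl]cuprate | [Li+].[Li+].[Li+].[O-]c1cc(OCc2ccccc2)ccc1[Cu-]c1ccc(OCc2ccccc2)cc1[O-]
F4 | step 6 | racemic ketone, rac-1-[2,4,6-tris(benzyloxy)-3-{1-[4-(benzyloxy)-2-hydroxyphenyl]-3-[4-(benzyloxy)phenyl]-3-oxopropyl}phenyl]-9-phenylnonan-1-one | O=C(CCCCCCCCc1ccccc1)c1c(OCc2ccccc2)cc(OCc2ccccc2)c(C(CC(=O)c2ccc(OCc3ccccc3)cc2)c2ccc(OCc3ccccc3)cc2O)c1OCc1ccccc1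
F5 | step 6 | (1R,3S)-diol, 1-[2,4,6-tris(benzyloxy)-3-{(1R,3S)-1-[4-(benzyloxy)-2-hydroxyphenyl]-3-[4-(benzyloxy)phenyl]-3-hydroxypropyl}phenyl]-9-phenylnonan-1-one | O=C(CCCCCCCCc1ccccc1)c1c(OCc2ccccc2)cc(OCc2ccccc2)c([C@H](C[C@H](O)c2ccc(OCc3ccccc3)cc2)c2ccc(OCc3ccccc3)cc2O)c1OCc1ccccc1
F6 | step 7 | silyl ether ketone, 1-[2,4,6-tris(benzyloxy)-3-{(1S)-1-[4-(benzyloxy)-2-(tert-butyldimethylsilyloxy)phenyl]-3-[4-(benzyloxy)phenyl]-3-oxopropyl}phenyl]-9-phenylnonan-1-one | O=C(CCCCCCCCc1ccccc1)c1c(OCc2ccccc2)cc(OCc2ccccc2)c([C@@H](CC(=O)c2ccc(OCc3ccccc3)cc2)c2ccc(OCc3ccccc3)cc2O[Si](C)(C)C(C)(C)C)c1OCc1ccccc1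
F7 | step 7 | silyl ether (3S)-carbinol, 1-[2,4,6-tris(benzyloxy)-3-{(1S,3S)-1-[4-(benzyloxy)-2-(tert-butyldimethylsilyloxy)phenyl]-3-[4-(benzyloxy)phenyl]-3-hydroxypropyl}phenyl]-9-phenylnonan-1-one | O=C(CCCCCCCCc1ccccc1)c1c(OCc2ccccc2)cc(OCc2ccccc2)c([C@@H](C[C@H](O)c2ccc(OCc3ccccc3)cc2)c2ccc(OCc3ccccc3)cc2O[Si](C)(C)C(C)(C)C)c1OCc1ccccc1
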